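Locants: pyrrolo[1,2-a]azepine core N4, C1–C3, C5–C9, C9a (ring A pyrrolidine, ring B azepine); ring C = C9, C9a, C1, C12, C11 (carbinol), C10 (ethyl); ring D = spiro lactone C1–O–C14(=O)–C13(CH3)–C12; ring E = the 4-methyl-5-oxooxolan-2-yl group on C3 (C2′, C4′).
Cuts: C11–OH (back to the ketone), then C9–C10 of ring C, then the enol silane and the C11–propyl bond (thioester), then ring D (C12–C13, lactone C–O, C1–O through a C1 exocyclic alkene), then ring B (C9–C9a aldol, N4–C5) and ring E (C3–C2′ from the proline carboxyl carbon).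
Forward: ring A is cis-4-hydroxy-D-proline; ring E is grown on its carboxyl carbon, ring B is closed by N-alkylation and aldol condensation on the 4-oxo group, ring D is spiro-annulated on that carbon, ring C is closed last and its ketone reduced.
Enabling feature: the enamine N4–C9a=C9 of rings A/B has its β-carbon C9 bonded to C10, which is α to the oxygenated C11, so C9a and C11 are 1,4-related and the C9–C10 bond joins two nucleophilic carbons (enamine β-carbon and ketone α-carbon); it can only be made oxidatively.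
Stereochemistry: C3 from D-hydroxyproline; C2′ by Felkin–Anh allylation; C4′ by hydrogenation cis to the ring substituent; C1 by boryl-copper addition anti to ring E, then oxidation with retention (a carbon nucleophile adding to the C1 ketone would enter anti to ring E and give the wrong spiro centre, so oxygen is put on last);
C13 by SN2 inversion of methyl (R)-lactate triflate; C12 and C10 by the cis C/D fusion and equilibration next to the C11 ketone; C11 by hydride attack anti to ring D.

Key step: step 16

Remark: alkene 17 is used as formed because its geometry is erased in step 11, and the C12 centre made in step 13 is provisional until ring C is closed; compounds 1, 4, 10, 15, 20 and 24 are purchased.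

Step 1
Reactants: 1 methyl (2R,4R)-1-(tert-butoxycarbonyl)-4-hydroxypyrrolidine-2-carboxylate (N-Boc-cis-4-hydroxy-D-proline methyl ester)
Product: 2 methyl (2R,4R)-1-(tert-butoxycarbonyl)-4-[(tert-butyldimethylsilyl)oxy]pyrrolidine-2-carboxylate
Conditions: TBSCl, imidazole, DMF, 23 °C
Reagents that add atoms: tert-butyldimethylsilyl chloride, CC(C)(C)[Si](C)(C)Cl
Why: Imidazole-mediated O-silylation protects the secondary alcohol (the later ketone oxygen) through the hydride and organozinc steps without touching a stereocentre.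

Step 2
Reactants: 2 methyl (2R,4R)-1-(tert-butoxycarbonyl)-4-[(tert-butyldimethylsilyl)oxy]pyrrolidine-2-carboxylate
Product: 3 tert-butyl (2R,4R)-4-[(tert-butyldimethylsilyl)oxy]-2-formylpyrrolidine-1-carboxylate
Conditions: i-Bu2AlH, toluene, −78 °C; MeOH, aq. potassium sodium tartrate
Reagents that add atoms: none
Why: Partial reduction of the methyl ester at −78 °C stops at the aluminium hemiacetal, which releases the N-carbamoyl α-amino aldehyde on work-up without loss of configuration at C2.

Step 3
Reactants: 3 tert-butyl (2R,4R)-4-[(tert-butyldimethylsilyl)oxy]-2-formylpyrrolidine-1-carboxylate; 4 methyl 2-(bromomethyl)prop-2-enoate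
Product: 6 tert-butyl (2R,4R)-4-[(tert-butyldimethylsilyl)oxy]-2-[(2S)-4-methylidene-5-oxooxolan-2-yl]pyrrolidine-1-carboxylate, via hydroxy ester 5 (not isolated)
Conditions: Zn dust, THF/sat. aq. NH4Cl, 23 °C; then TsOH·H2O (cat.), CH2Cl2, 23 °C
Reagents that add atoms: none
Why: Barbier-type zinc allylation followed by acid lactonisation (Dreiding–Schmidt α-methylene lactone synthesis), in which the allylzinc adds in a Felkin–Anh sense anti to the carbamate nitrogen (chelation being suppressed in the aqueous medium) and so sets the carbinol carbon C2′ as S with N and O anti.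

Step 4
Reactants: 6 tert-butyl (2R,4R)-4-[(tert-butyldimethylsilyl)oxy]-2-[(2S)-4-methylidene-5-oxooxolan-2-yl]pyrrolidine-1-carboxylate
Product: 7 tert-butyl (2R,4R)-4-[(tert-butyldimethylsilyl)oxy]-2-[(2S,4S)-4-methyl-5-oxooxolan-2-yl]pyrrolidine-1-carboxylate
Conditions: H2 (1 atm), Pd/C (10%), EtOAc, 23 °C
Reagents that add atoms: none
Why: Heterogeneous hydrogenation adds hydrogen to the exocyclic alkene from the lactone face opposite the pyrrolidinyl group, giving the cis-2,4-disubstituted lactone and hence the 4′S methyl centre.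

Step 5
Reactants: 7 tert-butyl (2R,4R)-4-[(tert-butyldimethylsilyl)oxy]-2-[(2S,4S)-4-methyl-5-oxooxolan-2-yl]pyrrolidine-1-carboxylate
Product: 8 tert-butyl (2R,4R)-4-hydroxy-2-[(2S,4S)-4-methyl-5-oxooxolan-2-yl]pyrrolidine-1-carboxylate
Conditions: HF·pyridine, THF, 0 → 23 °C
Reagents that add atoms: none
Why: Fluoride cleaves the silyl ether by Si–F bond formation while the carbamate and the lactone are inert to buffered HF.

Step 6
Reactants: 8 tert-butyl (2R,4R)-4-hydroxy-2-[(2S,4S)-4-methyl-5-oxooxolan-2-yl]pyrrolidine-1-carboxylate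
Product: 9 tert-butyl (2R)-2-[(2S,4S)-4-methyl-5-oxooxolan-2-yl]-4-oxopyrrolidine-1-carboxylate
Conditions: Dess–Martin periodinane, CH2Cl2, 23 °C
Reagents that add atoms: none
Why: Dess–Martin oxidation turns the secondary alcohol into the ketone under neutral conditions that do not epimerise the lactone α-centre or C2.

Step 7
Reactants: 9 tert-butyl (2R)-2-[(2S,4S)-4-methyl-5-oxooxolan-2-yl]-4-oxopyrrolidine-1-carboxylate; 10 2-(4-bromobutyl)-1,3-dioxolane
Product: 12 (3S,5S)-5-{(2R)-1-[4-(1,3-dioxolan-2-yl)butyl]-4-oxopyrrolidin-2-yl}-3-methyloxolan-2-one, via pyrrolidinium trifluoroacetate 11 (not isolated)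
Conditions: CF3CO2H, CH2Cl2, 0 °C; evaporate; then 10, i-Pr2NEt, NaI (cat.), MeCN, 50 °C
Reagents that add atoms: none
Why: Acidolysis removes the tert-butyl carbamate and the secondary amine is alkylated in situ by SN2 displacement of the primary bromide (iodide catalysis), so that the self-condensing free 3-pyrrolidinone is never stored.

Step 8
Reactants: 12 (3S,5S)-5-{(2R)-1-[4-(1,3-dioxolan-2-yl)butyl]-4-oxopyrrolidin-2-yl}-3-methyloxolan-2-one
Product: 14 (3R)-3-[(2S,4S)-4-methyl-5-oxooxolan-2-yl]-2,3,5,6,7,8-hexahydro-1H-pyrrolo[1,2-a]azepin-1-one (bicyclic 2-amino enone), via amino aldehyde 13 (not isolated)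
Conditions: 2 M aq. HCl/THF, 45 °C; then aq. NaHCO3
Reagents that add atoms: none
Why: Acid unmasks the aldehyde and catalyses an intramolecular aldol condensation (7-enolexo closure) in which only the ketone α-carbon next to nitrogen can reach the aldehyde without forming a bridged ring, and irreversible dehydration gives the conjugated 2-amino enone that contains ring B and the C9a=C9 enamine.

Step 9
Reactants: 15 (diethoxyphosphoryl)acetic acid
Product: 16 S-ethyl 2-(diethoxyphosphoryl)ethanethioate
Conditions: EtSH, N,N′-dicyclohexylcarbodiimide, DMAP (cat.), CH2Cl2, 0 → 23 °C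
Reagents that add atoms: ethanethiol, CCS
Why: Carbodiimide (Steglich-type) coupling of the phosphonoacetic acid with the thiol gives the thioester-stabilised olefination reagent.

Step 10
Reactants: 14 (3R)-3-[(2S,4S)-4-methyl-5-oxooxolan-2-yl]-2,3,5,6,7,8-hexahydro-1H-pyrrolo[1,2-a]azepin-1-one; 16 S-ethyl 2-(diethoxyphosphoryl)ethanethioate
Product: 17 S-ethyl (2E)-2-{(3R)-3-[(2S,4S)-4-methyl-5-oxooxolan-2-yl]-2,3,5,6,7,8-hexahydro-1H-pyrrolo[1,2-a]azepin-1-ylidene}ethanethioate
Conditions: NaH, THF, 0 → 50 °C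
Reagents that add atoms: none
Why: Horner–Wadsworth–Emmons olefination of the ring ketone installs the two-carbon thioester arm and makes C1 an sp2 carbon, so that the C1–O bond can be formed last and from the open face.

Step 11
Reactants: 17 S-ethyl (2E)-2-{(3R)-3-[(2S,4S)-4-methyl-5-oxooxolan-2-yl]-2,3,5,6,7,8-hexahydro-1H-pyrrolo[1,2-a]azepin-1-ylidene}ethanethioate
Product: 19 S-ethyl 2-{(1R,3R)-1-hydroxy-3-[(2S,4S)-4-methyl-5-oxooxolan-2-yl]-2,3,5,6,7,8-hexahydro-1H-pyrrolo[1,2-a]azepin-1-yl}ethanethioate, via tertiary boronate 18 (not isolated)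
Conditions: B2pin2, CuCl (10 mol %), Xantphos (10 mol %), NaOt-Bu (20 mol %), i-PrOH (2 equiv), THF, 23 °C; then NaBO3·4H2O, THF/H2O, 0 → 23 °C
Reagents that add atoms: sodium perborate tetrahydrate (NaBO3·4H2O), [Na+].[O-]OB=O
Why: Copper-catalysed conjugate borylation of the β,β-disubstituted unsaturated thioester delivers boron to C1 from the face opposite the pseudoaxial ring E substituent on C3 (the δ-carbon C9 is deactivated by the enamine nitrogen), and perborate oxidation with retention gives the tertiary alcohol with oxygen trans to ring E, which sets C1 as R.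

Step 12
Reactants: 20 methyl (2R)-2-hydroxypropanoate (methyl (R)-lactate)
Product: 21 methyl (2R)-2-{[(trifluoromethyl)sulfonyl]oxy}propanoate
Conditions: (CF3SO2)2O, 2,6-lutidine, CH2Cl2, −78 → 0 °C
Reagents that add atoms: trifluoromethanesulfonic anhydride, O=S(=O)(OS(=O)(=O)C(F)(F)F)C(F)(F)F
Why: O-sulfonylation of the α-hydroxy ester proceeds with retention and gives an α-carbonyl-activated SN2 electrophile.

Step 13
Reactants: 19 S-ethyl 2-{(1R,3R)-1-hydroxy-3-[(2S,4S)-4-methyl-5-oxooxolan-2-yl]-2,3,5,6,7,8-hexahydro-1H-pyrrolo[1,2-a]azepin-1-yl}ethanethioate; 21 methyl (2R)-2-{[(trifluoromethyl)sulfonyl]oxy}propanoate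
Product: 23 S-ethyl (1R,3R,12S,13R)-13-methyl-3-[(2S,4S)-4-methyl-5-oxooxolan-2-yl]-14-oxo spiro lactone 12-carbothioate (ring D lactone C1–O–C14(=O)–C13–C12 spiro at C1 of the 2,3,5,6,7,8-hexahydro-1H-pyrrolo[1,2-a]azepine), via hydroxy diester 22 (not isolated)
Conditions: LiN(SiMe3)2 (2.1 equiv), THF, −78 °C; then 21, −78 → −40 °C; AcOH, −78 °C; then 2-hydroxypyridine (cat.), toluene, 60 °C
Reagents that add atoms: none
Why: Fráter–Seebach-type alkylation of the alkoxide–thioester enolate dianion displaces triflate with inversion and so sets C13 as R, the electrophile entering anti to the larger C9a flank of the lithium chelate so that the thioester on C12 lies cis to C9a, and the tertiary alcohol then closes ring D by acyl substitution on the methyl ester.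

Step 14
Reactants: 23 S-ethyl (1R,3R,12S,13R)-13-methyl-3-[(2S,4S)-4-methyl-5-oxooxolan-2-yl]-14-oxo spiro lactone 12-carbothioate; 24 n-propylzinc bromide
Product: 25 1-[(1R,3R,12S,13R)-13-methyl-3-[(2S,4S)-4-methyl-5-oxooxolan-2-yl]-14-oxo spiro lactone-12-yl]butan-1-one (C12 butanoyl ketone of the spiro lactone enamine)
Conditions: n-PrZnBr, PdCl2(PPh3)2 (5 mol %), THF/toluene, 23 °C; aq. NH4Cl
Reagents that add atoms: none
Why: Fukuyama coupling (oxidative addition of zerovalent palladium into the C–S bond, transmetalation from zinc, reductive elimination) converts the thioester into the propyl ketone under neutral conditions that leave the lactones, the enamine and the acidic C12–H untouched.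

Step 15
Reactants: 25 1-[(1R,3R,12S,13R)-13-methyl-3-[(2S,4S)-4-methyl-5-oxooxolan-2-yl]-14-oxo spiro lactone-12-yl]butan-1-one
Product: 26 (Z)-tert-butyldimethylsilyl enol ether of 25 (C12–C(OSi)=CH–CH2CH3 with OSi and ethyl cis; 1R,3R,12S,13R)
Conditions: KN(SiMe3)2, THF, −78 °C; then TBSCl, −78 → −40 °C
Reagents that add atoms: tert-butyldimethylsilyl chloride, CC(C)(C)[Si](C)(C)Cl
Why: Kinetic deprotonation at the unhindered CH2 of the propyl ketone (the other α-carbon is a methine next to the quaternary spiro carbon) gives the Z-enolate, which is O-silylated to the Z-silyl enol ether.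

Step 16
Reactants: 26 (Z)-tert-butyldimethylsilyl enol ether of 25
Product: 27 (1R,3R,10S,12S,13R)-10-ethyl-13-methyl-3-[(2S,4S)-4-methyl-5-oxooxolan-2-yl] tetracyclic enamine 11,14-dione (rings A–D with the C9=C9a enamine, the C11 ketone and the ring D lactone)
Conditions: undivided cell, reticulated vitreous carbon anode, Pt cathode, constant current, 2.1 F/mol; 0.1 M LiClO4, 2,6-lutidine (4 equiv), MeOH/CH2Cl2 (1:4), 23 °C
Reagents that add atoms: none
Why: Proposed new method: removal of one electron from the enamine at the anode gives a radical cation that is attacked at its β-carbon C9 by the silyl enol ether carbon C10; the α-silyloxy radical so formed is oxidised further, methanol takes the silyl group to leave the C11 ketone, and 2,6-lutidine removes the C9 proton of the iminium ion to return the now tetrasubstituted enamine. The closest known reaction types are anodic couplings of electron-rich alkenes with tethered enol ethers and oxidative couplings of transient enamine radical cations with enol silanes, neither of which has used a preformed bicyclic tertiary enamine. Ring C closes by a six-membered cyclisation in which both the C9a=C9 and the C11=C10 double bonds lie inside the new ring (endo with respect to each π bond). The new centre C10 arises in a chair-like transition state fixed by the Z-enol ether and the cis arrangement of the side chain and C9a on ring D, and, being α to the new ketone and allylic, it can settle in the configuration with ethyl pseudoaxial (no A(1,2) strain with C8), which is 10S; C12 is held by the cis C/D ring fusion. The step needs oxidation of the enamine in preference to the enol ether, which the lower oxidation potential of a trialkyl enamine should secure, and capture of the radical cation by carbon before methanol, which the intramolecular six-membered reach and the lutidine-buffered, methanol-poor medium should secure.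

Step 17
Reactants: 27 (1R,3R,10S,12S,13R)-10-ethyl-13-methyl-3-[(2S,4S)-4-methyl-5-oxooxolan-2-yl] tetracyclic enamine 11,14-dione
Product: 28 (1R,3R,10S,11R,12R,13R)-10-ethyl-11-hydroxy-13-methyl-3-[(2S,4S)-4-methyl-5-oxooxolan-2-yl] tetracyclic enamine lactone (target)
Conditions: LiBH(s-Bu)3, THF, −78 °C; H2O
Reagents that add atoms: none
Why: Hydride from the bulky borohydride approaches the ring C ketone along the equatorial trajectory on the face opposite the pseudoaxial lactone oxygen on C1 and the fused ring D, giving the axial 11R carbinol cis to the lactone, while the lactones are not reduced at −78 °C.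

Compound list
1 | methyl (2R,4R)-1-(tert-butoxycarbonyl)-4-hydroxypyrrolidine-2-carboxylate | COC(=O)[C@H]1C[C@@H](O)CN1C(=O)OC(C)(C)C | starting material
2 | methyl (2R,4R)-1-(tert-butoxycarbonyl)-4-[(tert-butyldimethylsilyl)oxy]pyrrolidine-2-carboxylate | COC(=O)[C@H]1C[C@@H](O[Si](C)(C)C(C)(C)C)CN1C(=O)OC(C)(C)C | intermediate
3 | tert-butyl (2R,4R)-4-[(tert-butyldimethylsilyl)oxy]-2-formylpyrrolidine-1-carboxylate | O=C[C@H]1C[C@@H](O[Si](C)(C)C(C)(C)C)CN1C(=O)OC(C)(C)C | intermediate
4 | methyl 2-(bromomethyl)prop-2-enoate | C=C(CBr)C(=O)OC | starting material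
5 | methyl (4S)-4-{(2R,4R)-1-(tert-butoxycarbonyl)-4-[(tert-butyldimethylsilyl)oxy]pyrrolidin-2-yl}-4-hydroxy-2-methylidenebutanoate (not isolated) | C=C(C[C@H](O)[C@H]1C[C@@H](O[Si](C)(C)C(C)(C)C)CN1C(=O)OC(C)(C)C)C(=O)OC | intermediate
6 | tert-butyl (2R,4R)-4-[(tert-butyldimethylsilyl)oxy]-2-[(2S)-4-methylidene-5-oxooxolan-2-yl]pyrrolidine-1-carboxylate | C=C1C[C@H](OC1=O)[C@H]1C[C@@H](O[Si](C)(C)C(C)(C)C)CN1C(=O)OC(C)(C)C | intermediate
7 | tert-butyl (2R,4R)-4-[(tert-butyldimethylsilyl)oxy]-2-[(2S,4S)-4-methyl-5-oxooxolan-2-yl]pyrrolidine-1-carboxylate | C[C@H]1C[C@H](OC1=O)[C@H]1C[C@@H](O[Si](C)(C)C(C)(C)C)CN1C(=O)OC(C)(C)C | intermediate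
8 | tert-butyl (2R,4R)-4-hydroxy-2-[(2S,4S)-4-methyl-5-oxooxolan-2-yl]pyrrolidine-1-carboxylate | C[C@H]1C[C@H](OC1=O)[C@H]1C[C@@H](O)CN1C(=O)OC(C)(C)C | intermediate
9 | tert-butyl (2R)-2-[(2S,4S)-4-methyl-5-oxooxolan-2-yl]-4-oxopyrrolidine-1-carboxylate | C[C@H]1C[C@H](OC1=O)[C@H]1CC(=O)CN1C(=O)OC(C)(C)C | intermediate
10 | 2-(4-bromobutyl)-1,3-dioxolane | BrCCCCC1OCCO1 | starting material
11 | (2R)-2-[(2S,4S)-4-methyl-5-oxooxolan-2-yl]-4-oxopyrrolidin-1-ium trifluoroacetate (not isolated) | C[C@H]1C[C@H](OC1=O)[C@H]1CC(=O)C[NH2+]1.[O-]C(=O)C(F)(F)F | intermediate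
12 | (3S,5S)-5-{(2R)-1-[4-(1,3-dioxolan-2-yl)butyl]-4-oxopyrrolidin-2-yl}-3-methyloxolan-2-one | C[C@H]1C[C@H](OC1=O)[C@H]1CC(=O)CN1CCCCC1OCCO1 | intermediate
13 | 5-{(2R)-2-[(2S,4S)-4-methyl-5-oxooxolan-2-yl]-4-oxopyrrolidin-1-yl}pentanal (not isolated) | C[C@H]1C[C@H](OC1=O)[C@H]1CC(=O)CN1CCCCC=O | intermediate
14 | (3R)-3-[(2S,4S)-4-methyl-5-oxooxolan-2-yl]-2,3,5,6,7,8-hexahydro-1H-pyrrolo[1,2-a]azepin-1-one | C1=C2N(CCCC1)[C@@H]([C@@H]1C[C@H](C)C(=O)O1)CC2=O | intermediate
15 | (diethoxyphosphoryl)acetic acid | OC(=O)CP(=O)(OCC)OCC | starting material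
16 | S-ethyl 2-(diethoxyphosphoryl)ethanethioate | CCSC(=O)CP(=O)(OCC)OCC | intermediate
17 | S-ethyl (2E)-2-{(3R)-3-[(2S,4S)-4-methyl-5-oxooxolan-2-yl]-2,3,5,6,7,8-hexahydro-1H-pyrrolo[1,2-a]azepin-1-ylidene}ethanethioate | C1=C2N(CCCC1)[C@@H]([C@@H]1C[C@H](C)C(=O)O1)C\C2=C/C(=O)SCC | intermediate
18 | S-ethyl 2-{(1S,3R)-3-[(2S,4S)-4-methyl-5-oxooxolan-2-yl]-1-(4,4,5,5-tetramethyl-1,3,2-dioxaborolan-2-yl)-2,3,5,6,7,8-hexahydro-1H-pyrrolo[1,2-a]azepin-1-yl}ethanethioate (boron trans to ring E; not isolated) | C1=C2N(CCCC1)[C@@H]([C@@H]1C[C@H](C)C(=O)O1)C[C@@]2(B1OC(C)(C)C(C)(C)O1)CC(=O)SCC | intermediate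
19 | S-ethyl 2-{(1R,3R)-1-hydroxy-3-[(2S,4S)-4-methyl-5-oxooxolan-2-yl]-2,3,5,6,7,8-hexahydro-1H-pyrrolo[1,2-a]azepin-1-yl}ethanethioate (hydroxyl trans to ring E) | C1=C2N(CCCC1)[C@@H]([C@@H]1C[C@H](C)C(=O)O1)C[C@@]2(O)CC(=O)SCC | intermediate
20 | methyl (2R)-2-hydroxypropanoate | C[C@@H](O)C(=O)OC | starting material
21 | methyl (2R)-2-{[(trifluoromethyl)sulfonyl]oxy}propanoate | C[C@@H](OS(=O)(=O)C(F)(F)F)C(=O)OC | intermediate
22 | methyl (2R,3S)-3-[(ethylsulfanyl)carbonyl]-3-{(1R,3R)-1-hydroxy-3-[(2S,4S)-4-methyl-5-oxooxolan-2-yl]-2,3,5,6,7,8-hexahydro-1H-pyrrolo[1,2-a]azepin-1-yl}-2-methylpropanoate (not isolated) | C1=C2N(CCCC1)[C@@H]([C@@H]1C[C@H](C)C(=O)O1)C[C@@]2(O)[C@@H](C(=O)SCC)[C@@H](C)C(=O)OC | intermediate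
23 | S-ethyl (1R,3R,12S,13R)-13-methyl-3-[(2S,4S)-4-methyl-5-oxooxolan-2-yl]-14-oxo spiro lactone 12-carbothioate (ring D spiro at C1 of the hexahydropyrrolo[1,2-a]azepine enamine; thioester cis to C9a and to the C13 methyl) | C1=C2N(CCCC1)[C@@H]([C@@H]1C[C@H](C)C(=O)O1)C[C@]23OC(=O)[C@H](C)[C@@H]3C(=O)SCC | intermediate
24 | n-propylzinc bromide | CCC[Zn]Br | starting material
25 | 1-[(1R,3R,12S,13R)-13-methyl-3-[(2S,4S)-4-methyl-5-oxooxolan-2-yl]-14-oxo spiro lactone-12-yl]butan-1-one | C1=C2N(CCCC1)[C@@H]([C@@H]1C[C@H](C)C(=O)O1)C[C@]23OC(=O)[C@H](C)[C@@H]3C(=O)CCC | intermediate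
26 | (Z)-tert-butyldimethylsilyl enol ether of 25 (1R,3R,12S,13R) | C1=C2N(CCCC1)[C@@H]([C@@H]1C[C@H](C)C(=O)O1)C[C@]23OC(=O)[C@H](C)[C@@H]3/C(O[Si](C)(C)C(C)(C)C)=C/CC | intermediate
27 | (1R,3R,10S,12S,13R)-10-ethyl-13-methyl-3-[(2S,4S)-4-methyl-5-oxooxolan-2-yl] tetracyclic enamine 11,14-dione | CC[C@H]1C2=C3N(CCCC2)[C@@H]([C@@H]2C[C@H](C)C(=O)O2)C[C@]32OC(=O)[C@H](C)[C@@H]2C1=O | intermediate
28 | (1R,3R,10S,11R,12R,13R)-10-ethyl-11-hydroxy-13-methyl-3-[(2S,4S)-4-methyl-5-oxooxolan-2-yl] tetracyclic enamine lactone | CC[C@H]1C2=C3N(CCCC2)[C@@H]([C@@H]2C[C@H](C)C(=O)O2)C[C@]32OC(=O)[C@H](C)[C@@H]2[C@@H]1O | target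

Total step count: 17 (steps 9 and 12 prepare reagents). Longest linear sequence: 15 steps (1 → 28 through steps 1–8, 10, 11 and 13–17).

Steps most likely to fail

Step 16 (anodic ring closure). The radical cation may be trapped by methanol at C9, the product enamine may be oxidised further, or the six-membered closure may be too slow. The fallback uses polar, known chemistry and sets out from 26. The enamine is first stored as its iminium tetrafluoroborate (HBF4·OEt2, 1 equiv, CH2Cl2, −78 °C). The silyl enol ether is then brominated with N-bromosuccinimide to the α-bromo ketone F1. Addition of i-Pr2NEt releases the enamine, whose C9 displaces bromide in an intramolecular Stork enamine alkylation, and loss of the C9 proton returns the route at 27.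

Step 13 (alkylation and lactonisation). The hindered enolate may eliminate the triflate instead of substituting it, or substitution may be slow enough for retro-aldol cleavage and loss of the C13 configuration. The fallback sets out from 19 and replaces the SN2 step by a carbonyl addition. The dianion of 19 is added to methyl pyruvate and the adduct lactonises to the α-hydroxy lactone F2. The tertiary α-hydroxyl is then removed with SmI2 (THF, t-BuOH), and protonation of the resulting lactone enolate from the face away from the C12 thioester should give the cis methyl group and return the route at 23.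

Step 11 (borylation and oxidation). Boron may add at C9 (1,6-addition), facial selectivity at C1 may be poor, or the perborate step may oxidise the enamine or cleave the thioester. The fallback sets out from 17 and uses silicon as the oxygen surrogate. Copper-catalysed conjugate silylation (Me2PhSi–Bpin, CuCl, NaOt-Bu, MeOH, THF) gives the β-silyl thioester F3, with silicon anti to ring E. Fleming–Tamao oxidation is then run with the enamine protonated (HBF4·OEt2; then KF, m-chloroperbenzoic acid, DMF) and proceeds with retention, returning the route at 19.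

Further compounds
F1 | step 16 | 2-bromo-1-[(1R,3R,12S,13R)-13-methyl-3-[(2S,4S)-4-methyl-5-oxooxolan-2-yl]-14-oxo spiro lactone-12-yl]butan-1-one (both bromide epimers; handled as its iminium tetrafluoroborate) | C1=C2N(CCCC1)[C@@H]([C@@H]1C[C@H](C)C(=O)O1)C[C@]23OC(=O)[C@H](C)[C@@H]3C(=O)C(Br)CC
F2 | step 13 | S-ethyl (1R,3R,12S)-13-hydroxy-13-methyl-3-[(2S,4S)-4-methyl-5-oxooxolan-2-yl]-14-oxo spiro lactone 12-carbothioate (both C13 epimers) | C1=C2N(CCCC1)[C@@H]([C@@H]1C[C@H](C)C(=O)O1)C[C@]23OC(=O)C(C)(O)[C@@H]3C(=O)SCC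
F3 | step 11 | S-ethyl 2-{(3R)-1-[dimethyl(phenyl)silyl]-3-[(2S,4S)-4-methyl-5-oxooxolan-2-yl]-2,3,5,6,7,8-hexahydro-1H-pyrrolo[1,2-a]azepin-1-yl}ethanethioate (silicon trans to ring E) | C1=C2N(CCCC1)[C@@H]([C@@H]1C[C@H](C)C(=O)O1)C[C@@]2([Si](C)(C)c1ccccc1)CC(=O)SCC
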